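## Structural features

The target is an isoflavan: a 7-hydroxychroman (ring A fused to the dihydropyran ring C) that carries at C3 a ring B with 2'-OMe, a free 3',4'-catechol and a 2-methylbut-3-en-2-yl (tert-prenyl) group at C5'. C3 is the only stereocentre (R); it has no stereogenic neighbour, is benzylic to ring B and lies between the methylene groups C2 and C4, so it is configurationally safe once the carbonyl used to set it has been reduced. The fragile parts are the catechol (air oxidation, worst under base), the ortho-(tert-prenyl)phenol (acid closes it to a dihydrobenzofuran) and the terminal alkene, which excludes hydrogenation and hydrogenolysis once it is in place. The real difficulty is twofold: a ring B with five different substituents in fixed order, and an aryl ether O1–C8a on a ring A that offers no handle beyond its own oxygen pattern. Ring A carries only O1 on C8a, the hydroxyl on C7 and the arm C4 on C4a, so it is a 4-alkylphenol with one extra oxygen meta to the hydroxyl and ortho to the alkyl group. Oxidation of that phenol in methanol to the 4-methoxycyclohexa-2,5-dienone makes C8a an enone β-carbon six atoms away from the C2 hydroxyl, and the key step uses exactly this. The same reactivity forces one design change: a free C2 hydroxyl can reach C4a through a five-membered transition state during the oxidation and would give a spiro ether, so it is kept silylated until the dienone exists.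

## Logic of the disconnections

25 ⇒ 24. The two O–Si bonds on ring B are cut last. The catechol is the most sensitive group and fluoride is the one reagent class that leaves the alkene and the ortho-(tert-prenyl)phenol alone. The forward step must be buffered and run without oxygen.

24 ⇒ 22 (through 23). The bond O1–C8a is cut and methanol is returned across C4a/C8a. Ring C and the aryl ether disappear, and ring A becomes a dienone whose two β-carbons lead to the same arene. The forward step must apply base before acid and needs the C2 hydroxyl free only at this moment.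

22 ⇒ 20 (through 21). The C4a–OMe bond is cut, which returns ring A to a plain para-substituted phenol, and the C2 oxygen is re-silylated. The oxidant must pick the one free phenol over the capped ring B and the alkene. The silyl ether must outlast the oxidation and then leave under acid too weak to ionise the quinol ether.

20 ⇒ 19 ⇒ 18. The O–allyl bond on ring A and the O–SiEt3 bond on C2 are cut. This defines an orthogonal set of three: allyl (zerovalent palladium), triethylsilyl (mild acid) and tert-butyldimethylsilyl (fluoride). Each removal must leave the other two.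

18 ⇒ 17 ⇒ 13 + 16. The bond C3–C4 is cut after C2 is raised to the acyl level, because C3 is then an enolate carbon and a chiral imide can set it. The molecule falls into a ring B two-carbon unit and a ring A benzyl unit. The forward step needs facial control on the chelated enolate, no equilibration of the acidic α-aryl centre, and a reductive release of the auxiliary.

16 ⇒ 15 ⇒ 14. The C–Br and O–allyl bonds are cut back to a bought hydroxybenzyl alcohol. The only demand is that the phenol is alkylated before the benzylic alcohol is activated.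

13 ⇒ 11 + 12, then 11 ⇒ 10 ⇒ 9 ⇒ 8. The N–acyl bond is cut, and then the bond C2–C3 in the sense of a one-carbon homologation of an aldehyde. The aldehyde is worth keeping until here because it controls the chemistry of ring B earlier. The homologation must avoid hydroxide, which would strip the aryl silyl ethers.

8 ⇒ 7 ⇒ 6 ⇒ 4 + 5. The C5'–C bond is cut by a retro-[3,3] shift to the O4' prenyl ether, and then the O4'–C bond. A tert-prenyl group ortho to a phenol oxygen is the signature of an aromatic Claisen rearrangement, and C5' is the only free ortho position. The para aldehyde makes the 4-hydroxyl the most acidic, so 5 goes on selectively. The thermal step must stop at the normal product, hence immediate silylation.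

4 ⇒ 3 ⇒ 2 ⇒ 1. The O2'–CH3 bond is cut. O2' is the least reactive oxygen (chelated to the aldehyde), so the other two are tied in a ketal while it is methylated. This reaches a bought trihydroxybenzaldehyde; the ketal must form on O3'/O4' and come off without harming the aldehyde.

## Other disconnections considered

Alternative 1: The cut is C4–C4a.
- **Forward key step.** The N-hydroxyphthalimide ester A2 already holds the O1–C8a ether and the C3 centre. At a cathode under nickel–bipyridine catalysis it would lose CO2 to give the primary C4 radical; nickel inserted into the C4a–Br bond would capture it, and reductive elimination would close ring C to chroman A1.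
- **In favour.** The aryl ether is made beforehand by ordinary phenol alkylation, so ring A needs no oxidation; on this point the alternative is better than the chosen plan. C3 is one atom away from the radical and is untouched, which makes it the equal of the chosen plan in stereochemical safety. C3 could also be set catalytically, without an auxiliary.
- **Against it here.** A1 has hydrogen at C5'. After ring closure the benzyl ether must be hydrogenolysed, O4' prenylated with 5, and the Claisen rearrangement run on the finished isoflavan. The SEM group must then leave an ortho-(tert-prenyl)phenol, for which acid is the wrong reagent. The primary radical sits next to the carbon bearing ring B and may undergo a 1,2-aryl shift or simple reduction before capture. Ring-closing reductive coupling is also less secure than the intermolecular case and needs a cell.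
- **Comparison.** Structure: this plan buys the O1–C8a bond, the chosen plan derives it from the oxygen pattern of ring A. Mechanism: radical capture at nickel against polar conjugate addition and elimination. Step economy: about five operations would follow A1 against one after 24, so the chosen plan should be shorter after the key step and comparable before it.

Alternative 2: The cuts are C4–C4a and O1–C2, made in one condensation.
- **Forward key step.** 3-(Triisopropylsilyloxy)phenol A4 and the 2-arylacrolein A5 would be joined on an arylboronic acid template. The boron-bound phenol attacks the aldehyde carbon through its ortho carbon, the derived ortho-quinone methide closes by oxa-6π electrocyclisation, and the isoflav-3-ene A3 results. Hydrogenation of C3=C4 with a chiral iridium N,P-ligand catalyst would then set C3.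
- **In favour.** It is the most convergent of the four plans and is better than the chosen one in step economy: ring C and both its bonds to ring A arise in one step, and the stereocentre comes from a catalyst instead of a stoichiometric auxiliary. The silyl end-game is equal.
- **Against it here.** Hydrogenation and the terminal alkene exclude each other, so A3 must lack the tert-prenyl group, which then has to be installed on the isoflavan after debenzylation. The enantioselectivity for a chromene whose aryl group has an ortho-methoxy substituent is hard to predict. A4 has two ortho positions and only sterics separate them. A5 is prone to polymerise, and making it needs the same one-carbon extension of a ring B aldehyde as the chosen plan.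
- **Comparison.** Structure: both plans build ring C onto a simple phenol, but only the chosen one can carry the alkene through. Mechanism: catalyst-controlled face selection on an alkene against auxiliary-controlled enolate alkylation, the latter being the more predictable here. Step economy: the alternative should be shorter overall.

Alternative 3: The cuts are C3–C1' and C4–C4a; ring C stays open.
- **Forward key step.** The aryllithium from bromide A7 would add to the vinylboronic ester A9, and the ate complex would be coupled with 1-bromo-2,4-bis(tert-butyldimethylsilyloxy)benzene A8 under palladium catalysis with a chiral ferrocenyl bisphosphine. Oxidative addition, 1,2-migration of ring B from boron to carbon and reductive elimination would give the secondary boronic ester A6. One-carbon homologation at boron, oxidation to the C2 alcohol, desilylation and a Mitsunobu closure of O1–C2 would follow.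
- **In favour.** Two skeletal bonds and the stereocentre form in one catalytic step, which is better than the chosen plan in convergence. The oxygen on C8a is bought with A8, so ring A never changes oxidation state, which is also better. The tert-prenyl group is carried from the start, as in the chosen plan (equal).
- **Against it here.** A7 lacks the aldehyde that makes O4' selectively alkylatable, so ring B would have to be rebuilt around a bromide. The migrating aryl group has an ortho-methoxy group and the electrophile an ortho-silyloxy group, both of which burden the coupling. The SEM ether on O3' must finally be removed beside the acid-sensitive ortho-(tert-prenyl)phenol. The Mitsunobu step must choose among several free phenols.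
- **Comparison.** Structure: it forms the bonds at C3 where the chosen plan forms C3–C4 and O1–C8a. Mechanism: stereospecific 1,2-metallate shift against enolate alkylation. Step economy: about five steps would follow A6, so the total should be about equal to the chosen plan.

Key step: step 17

Remark on the structures: with the ranking C2 (CH2O) > C1' > C4 > H the descriptor at C3 is R from 17 to 25, and it does not change on reduction, oxidation or ring closure. Ar stands for 3,4-bis(tert-butyldimethylsilyloxy)-2-methoxy-5-(2-methylbut-3-en-2-yl)phenyl.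

Assumption: the sodium enolate of the (R)-4-benzyl-2-oxazolidinone imide shows the usual sense of induction; 1, 5, 12, 14 and the reagents over the arrows are bought.

## Route

Step 1
Reactants: 1 2,3,4-trihydroxybenzaldehyde
Product: 2 4-hydroxy-2,2-diphenyl-1,3-benzodioxole-5-carbaldehyde
Conditions: Ph2CCl2, Ph2O, 175 °C
Reagents that add atoms: dichlorodiphenylmethane, ClC(Cl)(c1ccccc1)c1ccccc1
Why: Ketalisation of a catechol with a gem-dichloride; the 2-hydroxyl is hydrogen-bonded to the aldehyde and stays out, so the 3,4-pair closes the five-membered ketal.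

Step 2
Reactants: 2 4-hydroxy-2,2-diphenyl-1,3-benzodioxole-5-carbaldehyde
Product: 3 4-methoxy-2,2-diphenyl-1,3-benzodioxole-5-carbaldehyde
Conditions: MeI, K2CO3, DMF, rt
Reagents that add atoms: methyl iodide, CI
Why: Williamson methylation of the only free phenol; the chelated hydroxyl is slow but is the sole nucleophile present.

Step 3
Reactants: 3 4-methoxy-2,2-diphenyl-1,3-benzodioxole-5-carbaldehyde
Product: 4 3,4-dihydroxy-2-methoxybenzaldehyde
Conditions: AcOH/H2O (4:1), 100 °C
Reagents that add atoms: none
Why: Acid hydrolysis of the diphenylmethylene ketal through the stabilised diarylcarbenium ion; the methyl ether and the aldehyde are inert.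

Step 4
Reactants: 4 3,4-dihydroxy-2-methoxybenzaldehyde; 5 prenyl bromide
Product: 6 3-hydroxy-2-methoxy-4-[(3-methylbut-2-en-1-yl)oxy]benzaldehyde
Conditions: NaHCO3, NaI (cat.), DMF, 40 °C
Reagents that add atoms: none
Why: Williamson etherification under weak-base control: hydrogen carbonate deprotonates only the 4-hydroxyl, acidified by the para aldehyde, so O4' is alkylated and the 3-hydroxyl is left.

Step 5
Reactants: 6 3-hydroxy-2-methoxy-4-[(3-methylbut-2-en-1-yl)oxy]benzaldehyde
Product: 8 3,4-bis(tert-butyldimethylsilyloxy)-2-methoxy-5-(2-methylbut-3-en-2-yl)benzaldehyde, via catechol aldehyde 7 (not isolated)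
Conditions: PhNEt2, 185 °C, sealed tube, Ar; cool; CH2Cl2, 2,6-lutidine, TBSOTf, 0 °C to rt
Reagents that add atoms: tert-butyldimethylsilyl trifluoromethanesulfonate, CC(C)(C)[Si](C)(C)OS(=O)(=O)C(F)(F)F
Why: Aromatic Claisen rearrangement: the [3,3] shift delivers the tertiary allyl terminus to C5', the only free ortho position of the O4' ether, and tautomerisation restores the arene. Silylating the crude catechol in the same vessel removes the free phenol that would allow abnormal Claisen isomerisation or air oxidation; the triflate is reactive enough for the hindered O4'.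

Step 6
Reactants: 8 3,4-bis(tert-butyldimethylsilyloxy)-2-methoxy-5-(2-methylbut-3-en-2-yl)benzaldehyde
Product: 9 1,2-bis(tert-butyldimethylsilyloxy)-3-methoxy-4-(2-methoxyethenyl)-6-(2-methylbut-3-en-2-yl)benzene (E/Z mixture)
Conditions: MeOCH2PPh3Cl, NaN(SiMe3)2, THF, 0 °C; then 8, 0 °C to rt
Reagents that add atoms: (methoxymethyl)triphenylphosphonium chloride, COC[P+](c1ccccc1)(c1ccccc1)c1ccccc1.[Cl-]
Why: Wittig methoxymethylenation; the ylide is formed before the aldehyde is added, so no free amide base meets the aryl silyl ethers, and the alkene geometry is irrelevant.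

Step 7
Reactants: 9 1,2-bis(tert-butyldimethylsilyloxy)-3-methoxy-4-(2-methoxyethenyl)-6-(2-methylbut-3-en-2-yl)benzene
Product: 10 2-[3,4-bis(tert-butyldimethylsilyloxy)-2-methoxy-5-(2-methylbut-3-en-2-yl)phenyl]acetaldehyde
Conditions: TFA, H2O, CH2Cl2, 0 °C to rt; used crude
Reagents that add atoms: water, O
Why: Acid hydrolysis of an enol ether (C-protonation, hydration of the oxocarbenium ion, loss of methanol); aryl silyl ethers tolerate acid far better than base, and the capped phenols cannot cyclise onto the alkene.

Step 8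
Reactants: 10 2-[3,4-bis(tert-butyldimethylsilyloxy)-2-methoxy-5-(2-methylbut-3-en-2-yl)phenyl]acetaldehyde
Product: 11 2-[3,4-bis(tert-butyldimethylsilyloxy)-2-methoxy-5-(2-methylbut-3-en-2-yl)phenyl]acetic acid
Conditions: NaClO2, NaH2PO4, 2-methyl-2-butene, t-BuOH/H2O, 0 °C to rt
Reagents that add atoms: sodium chlorite, [Na+].[O-]Cl=O
Why: Pinnick oxidation; the scavenger alkene removes hypochlorous acid before it can chlorinate the electron-rich ring or the terminal alkene, and the weakly acidic buffer spares the silyl ethers.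

Step 9
Reactants: 11 2-[3,4-bis(tert-butyldimethylsilyloxy)-2-methoxy-5-(2-methylbut-3-en-2-yl)phenyl]acetic acid; 12 (4R)-4-benzyl-1,3-oxazolidin-2-one
Product: 13 (4R)-4-benzyl-3-{2-[3,4-bis(tert-butyldimethylsilyloxy)-2-methoxy-5-(2-methylbut-3-en-2-yl)phenyl]acetyl}-1,3-oxazolidin-2-one
Conditions: PivCl, Et3N, THF, −20 °C; then LiCl, 12, rt
Reagents that add atoms: none
Why: N-acylation through the mixed pivalic anhydride with lithium chloride activation; no alkyllithium is needed and the bulky pivaloyl carbonyl is not attacked.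

Step 10
Reactants: 14 4-(hydroxymethyl)phenol
Product: 15 [4-(prop-2-en-1-yloxy)phenyl]methanol
Conditions: allyl bromide, K2CO3, acetone, reflux
Reagents that add atoms: allyl bromide, C=CCBr
Why: Williamson etherification; carbonate deprotonates the phenol only, so the benzylic alcohol stays free.

Step 11
Reactants: 15 [4-(prop-2-en-1-yloxy)phenyl]methanol
Product: 16 1-(bromomethyl)-4-(prop-2-en-1-yloxy)benzene
Conditions: PBr3, Et2O, 0 °C; used fresh
Reagents that add atoms: phosphorus tribromide, BrP(Br)Br
Why: Conversion of a benzylic alcohol into the bromide through the phosphite ester; the allyl ether is inert at this temperature.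

Step 12
Reactants: 13 (4R)-4-benzyl-3-{2-[3,4-bis(tert-butyldimethylsilyloxy)-2-methoxy-5-(2-methylbut-3-en-2-yl)phenyl]acetyl}-1,3-oxazolidin-2-one; 16 1-(bromomethyl)-4-(prop-2-en-1-yloxy)benzene
Product: 17 (4R)-4-benzyl-3-{(2R)-2-[3,4-bis(tert-butyldimethylsilyloxy)-2-methoxy-5-(2-methylbut-3-en-2-yl)phenyl]-3-[4-(prop-2-en-1-yloxy)phenyl]propanoyl}-1,3-oxazolidin-2-one
Conditions: NaN(SiMe3)2 (1.0 equiv), THF, −78 °C; then 16, −78 to −30 °C
Reagents that add atoms: none
Why: Evans asymmetric alkylation: the chelated sodium Z-enolate is attacked by the benzylic bromide on the face opposite the auxiliary benzyl group, which with the (R)-auxiliary gives the (R) centre (ranking C=O > aryl > CH2Ar). Low temperature and no excess base protect the acidic α-aryl centre.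

Step 13
Reactants: 17 (4R)-4-benzyl-3-{(2R)-2-[3,4-bis(tert-butyldimethylsilyloxy)-2-methoxy-5-(2-methylbut-3-en-2-yl)phenyl]-3-[4-(prop-2-en-1-yloxy)phenyl]propanoyl}-1,3-oxazolidin-2-one
Product: 18 (2R)-2-[3,4-bis(tert-butyldimethylsilyloxy)-2-methoxy-5-(2-methylbut-3-en-2-yl)phenyl]-3-[4-(prop-2-en-1-yloxy)phenyl]propan-1-ol
Conditions: LiBH4, H2O (1 equiv), Et2O, 0 °C
Reagents that add atoms: none
Why: Reductive cleavage of the imide at the exocyclic carbonyl; no enolisation occurs, so C3 keeps its configuration, and the aryl silyl and allyl ethers do not react with borohydride.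

Step 14
Reactants: 18 (2R)-2-[3,4-bis(tert-butyldimethylsilyloxy)-2-methoxy-5-(2-methylbut-3-en-2-yl)phenyl]-3-[4-(prop-2-en-1-yloxy)phenyl]propan-1-ol
Product: 19 triethyl{(2R)-2-[3,4-bis(tert-butyldimethylsilyloxy)-2-methoxy-5-(2-methylbut-3-en-2-yl)phenyl]-3-[4-(prop-2-en-1-yloxy)phenyl]propoxy}silane
Conditions: TESCl, imidazole, CH2Cl2, 0 °C
Reagents that add atoms: chlorotriethylsilane, CC[Si](CC)(CC)Cl
Why: Silylation of the primary alcohol; the triethylsilyl ether is chosen because it survives the next two steps and is then lost to acid that leaves aryl tert-butyldimethylsilyl ethers alone.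

Step 15
Reactants: 19 triethyl{(2R)-2-[3,4-bis(tert-butyldimethylsilyloxy)-2-methoxy-5-(2-methylbut-3-en-2-yl)phenyl]-3-[4-(prop-2-en-1-yloxy)phenyl]propoxy}silane
Product: 20 4-{(2R)-2-[3,4-bis(tert-butyldimethylsilyloxy)-2-methoxy-5-(2-methylbut-3-en-2-yl)phenyl]-3-(triethylsilyloxy)propyl}phenol
Conditions: Pd(PPh3)4 (5 mol%), morpholine, THF, rt
Reagents that add atoms: none
Why: Tsuji–Trost deallylation: zerovalent palladium ionises the aryl allyl ether and morpholine traps the π-allyl complex; the tert-prenyl alkene has no leaving group and the medium is neither acidic nor hydroxylic, so all three silyl ethers remain.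

Step 16
Reactants: 20 4-{(2R)-2-[3,4-bis(tert-butyldimethylsilyloxy)-2-methoxy-5-(2-methylbut-3-en-2-yl)phenyl]-3-(triethylsilyloxy)propyl}phenol
Product: 22 4-{(2R)-2-[3,4-bis(tert-butyldimethylsilyloxy)-2-methoxy-5-(2-methylbut-3-en-2-yl)phenyl]-3-hydroxypropyl}-4-methoxycyclohexa-2,5-dien-1-one, via silyl ether dienone 21 (not isolated)
Conditions: PhI(OAc)2, MeOH, 0 °C; then PPTS (0.3 equiv), rt
Reagents that add atoms: methanol, CO
Why: Oxidative dearomatisation of a 4-alkylphenol with hypervalent iodine: ligand exchange at iodine, loss of iodobenzene and capture of the phenoxonium ion at the para carbon by the solvent. The triethylsilyl group keeps the C2 oxygen from closing a spiro ether at C4a and is then methanolysed by PPTS, an acid too weak to ionise the quinol ether.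

Step 17
Reactants: 22 4-{(2R)-2-[3,4-bis(tert-butyldimethylsilyloxy)-2-methoxy-5-(2-methylbut-3-en-2-yl)phenyl]-3-hydroxypropyl}-4-methoxycyclohexa-2,5-dien-1-one
Product: 24 (3R)-3-[3,4-bis(tert-butyldimethylsilyloxy)-2-methoxy-5-(2-methylbut-3-en-2-yl)phenyl]chroman-7-ol, via oxa-Michael adduct 23 (not isolated)
Conditions: DBU (0.2 equiv), dry CH2Cl2, 0 °C to rt; then camphorsulfonic acid (1.0 equiv), rt
Reagents that add atoms: none
Why: DBU activates the C2 hydroxyl, which adds to a β-carbon of the cross-conjugated dienone to give the cis-fused enone 23 and so forms O1–C8a. Camphorsulfonic acid then enolises the ketone, the doubly allylic methoxy group on C4a ionises to a cyclohexadienyl cation, and loss of the C8a proton gives the arene in which the former carbonyl oxygen is the C7 hydroxyl. The closest known reaction type is conjugate addition of heteroatom nucleophiles to 4-alkoxycyclohexa-2,5-dienones followed by loss of alcohol to give meta-functionalised phenols, together with base-mediated oxa-Michael closure of alcohols tethered to cyclohexadienones. Ring C closes in the 6-exo-trig mode. No lasting stereocentre is made: C4a and C8a are stereogenic only in 23 and both become sp2, while C3 has no acidic hydrogen and is untouched. Regioselectivity is not at issue because the two β-carbons lead to the same chromanol. The step needs chemoselectivity, secured by running the base stage first in dry dichloromethane, so that no cation at C4a exists while ring B or a 1,2-shift could intercept it, and by the silyl caps on ring B, which also keep the acid from a free ortho-(tert-prenyl)phenol.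

Step 18
Reactants: 24 (3R)-3-[3,4-bis(tert-butyldimethylsilyloxy)-2-methoxy-5-(2-methylbut-3-en-2-yl)phenyl]chroman-7-ol
Product: 25 4-[(3R)-7-hydroxy-3,4-dihydro-2H-chromen-3-yl]-3-methoxy-6-(2-methylbut-3-en-2-yl)benzene-1,2-diol
Conditions: TBAF, AcOH (1:1), THF, 0 °C, Ar
Reagents that add atoms: none
Why: Fluoride cleavage of the two aryl silyl ethers; acetic acid buffers the phenoxides so the catechol is not exposed to base and air, and no acid strong enough to cyclise the ortho-(tert-prenyl)phenol is present.

## Compound list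

1 | 2,3,4-trihydroxybenzaldehyde | O=Cc1ccc(O)c(O)c1O | starting material
2 | 4-hydroxy-2,2-diphenyl-1,3-benzodioxole-5-carbaldehyde | O=Cc1ccc2OC(c3ccccc3)(c3ccccc3)Oc2c1O | intermediate
3 | 4-methoxy-2,2-diphenyl-1,3-benzodioxole-5-carbaldehyde | O=Cc1ccc2OC(c3ccccc3)(c3ccccc3)Oc2c1OC | intermediate
4 | 3,4-dihydroxy-2-methoxybenzaldehyde | O=Cc1ccc(O)c(O)c1OC | intermediate
5 | prenyl bromide (1-bromo-3-methylbut-2-ene) | CC(C)=CCBr | starting material
6 | 3-hydroxy-2-methoxy-4-[(3-methylbut-2-en-1-yl)oxy]benzaldehyde | O=Cc1ccc(OCC=C(C)C)c(O)c1OC | intermediate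
7 | 3,4-dihydroxy-2-methoxy-5-(2-methylbut-3-en-2-yl)benzaldehyde | O=Cc1cc(C(C)(C)C=C)c(O)c(O)c1OC | intermediate (not isolated)
8 | 3,4-bis(tert-butyldimethylsilyloxy)-2-methoxy-5-(2-methylbut-3-en-2-yl)benzaldehyde | O=Cc1cc(C(C)(C)C=C)c(O[Si](C)(C)C(C)(C)C)c(O[Si](C)(C)C(C)(C)C)c1OC | intermediate
9 | 1,2-bis(tert-butyldimethylsilyloxy)-3-methoxy-4-(2-methoxyethenyl)-6-(2-methylbut-3-en-2-yl)benzene (E/Z mixture) | COC=Cc1cc(C(C)(C)C=C)c(O[Si](C)(C)C(C)(C)C)c(O[Si](C)(C)C(C)(C)C)c1OC | intermediate
10 | 2-[3,4-bis(tert-butyldimethylsilyloxy)-2-methoxy-5-(2-methylbut-3-en-2-yl)phenyl]acetaldehyde | O=CCc1cc(C(C)(C)C=C)c(O[Si](C)(C)C(C)(C)C)c(O[Si](C)(C)C(C)(C)C)c1OC | intermediate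
11 | 2-[3,4-bis(tert-butyldimethylsilyloxy)-2-methoxy-5-(2-methylbut-3-en-2-yl)phenyl]acetic acid | OC(=O)Cc1cc(C(C)(C)C=C)c(O[Si](C)(C)C(C)(C)C)c(O[Si](C)(C)C(C)(C)C)c1OC | intermediate
12 | (4R)-4-benzyl-1,3-oxazolidin-2-one | O=C1OC[C@@H](Cc2ccccc2)N1 | starting material
13 | (4R)-4-benzyl-3-{2-[3,4-bis(tert-butyldimethylsilyloxy)-2-methoxy-5-(2-methylbut-3-en-2-yl)phenyl]acetyl}-1,3-oxazolidin-2-one | O=C1OC[C@@H](Cc2ccccc2)N1C(=O)Cc1cc(C(C)(C)C=C)c(O[Si](C)(C)C(C)(C)C)c(O[Si](C)(C)C(C)(C)C)c1OC | intermediate
14 | 4-(hydroxymethyl)phenol | OCc1ccc(O)cc1 | starting material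
15 | [4-(prop-2-en-1-yloxy)phenyl]methanol | OCc1ccc(OCC=C)cc1 | intermediate
16 | 1-(bromomethyl)-4-(prop-2-en-1-yloxy)benzene | BrCc1ccc(OCC=C)cc1 | intermediate
17 | (4R)-4-benzyl-3-{(2R)-2-[3,4-bis(tert-butyldimethylsilyloxy)-2-methoxy-5-(2-methylbut-3-en-2-yl)phenyl]-3-[4-(prop-2-en-1-yloxy)phenyl]propanoyl}-1,3-oxazolidin-2-one | C=CC(C)(C)c1cc([C@@H](Cc2ccc(OCC=C)cc2)C(=O)N2C(=O)OC[C@H]2Cc2ccccc2)c(OC)c(O[Si](C)(C)C(C)(C)C)c1O[Si](C)(C)C(C)(C)C | intermediate
18 | (2R)-2-[3,4-bis(tert-butyldimethylsilyloxy)-2-methoxy-5-(2-methylbut-3-en-2-yl)phenyl]-3-[4-(prop-2-en-1-yloxy)phenyl]propan-1-ol | C=CC(C)(C)c1cc([C@@H](Cc2ccc(OCC=C)cc2)CO)c(OC)c(O[Si](C)(C)C(C)(C)C)c1O[Si](C)(C)C(C)(C)C | intermediate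
19 | triethyl{(2R)-2-[3,4-bis(tert-butyldimethylsilyloxy)-2-methoxy-5-(2-methylbut-3-en-2-yl)phenyl]-3-[4-(prop-2-en-1-yloxy)phenyl]propoxy}silane | C=CC(C)(C)c1cc([C@@H](Cc2ccc(OCC=C)cc2)CO[Si](CC)(CC)CC)c(OC)c(O[Si](C)(C)C(C)(C)C)c1O[Si](C)(C)C(C)(C)C | intermediate
20 | 4-{(2R)-2-[3,4-bis(tert-butyldimethylsilyloxy)-2-methoxy-5-(2-methylbut-3-en-2-yl)phenyl]-3-(triethylsilyloxy)propyl}phenol | C=CC(C)(C)c1cc([C@@H](Cc2ccc(O)cc2)CO[Si](CC)(CC)CC)c(OC)c(O[Si](C)(C)C(C)(C)C)c1O[Si](C)(C)C(C)(C)C | intermediate
21 | 4-{(2R)-2-[3,4-bis(tert-butyldimethylsilyloxy)-2-methoxy-5-(2-methylbut-3-en-2-yl)phenyl]-3-(triethylsilyloxy)propyl}-4-methoxycyclohexa-2,5-dien-1-one | C=CC(C)(C)c1cc([C@@H](CC2(OC)C=CC(=O)C=C2)CO[Si](CC)(CC)CC)c(OC)c(O[Si](C)(C)C(C)(C)C)c1O[Si](C)(C)C(C)(C)C | intermediate (not isolated)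
22 | 4-{(2R)-2-[3,4-bis(tert-butyldimethylsilyloxy)-2-methoxy-5-(2-methylbut-3-en-2-yl)phenyl]-3-hydroxypropyl}-4-methoxycyclohexa-2,5-dien-1-one | C=CC(C)(C)c1cc([C@@H](CC2(OC)C=CC(=O)C=C2)CO)c(OC)c(O[Si](C)(C)C(C)(C)C)c1O[Si](C)(C)C(C)(C)C | intermediate
23 | (3R)-3-[3,4-bis(tert-butyldimethylsilyloxy)-2-methoxy-5-(2-methylbut-3-en-2-yl)phenyl]-4a-methoxy-2,3,4,4a,8,8a-hexahydro-7H-chromen-7-one (cis-fused, mixture at C4a/C8a) | C=CC(C)(C)c1cc([C@@H]2COC3CC(=O)C=CC3(OC)C2)c(OC)c(O[Si](C)(C)C(C)(C)C)c1O[Si](C)(C)C(C)(C)C | intermediate (not isolated)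
24 | (3R)-3-[3,4-bis(tert-butyldimethylsilyloxy)-2-methoxy-5-(2-methylbut-3-en-2-yl)phenyl]chroman-7-ol | C=CC(C)(C)c1cc([C@@H]2COc3cc(O)ccc3C2)c(OC)c(O[Si](C)(C)C(C)(C)C)c1O[Si](C)(C)C(C)(C)C | intermediate
25 | 4-[(3R)-7-hydroxy-3,4-dihydro-2H-chromen-3-yl]-3-methoxy-6-(2-methylbut-3-en-2-yl)benzene-1,2-diol (CNP0167796.1) | C=CC(C)(C)c1cc([C@@H]2COc3cc(O)ccc3C2)c(OC)c(O)c1O | target

## Step count and least certain steps

Total: 18 steps. Longest linear sequence: 16 steps (steps 1 to 9 and 12 to 18); steps 10 and 11 form the side branch.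

**Step 17 (key step).** The conjugate addition may be slow or lie on the side of the open dienone; the amidine may strip an aryl silyl group if water is present; and in the acid stage a 1,2-shift of the quinol ether or attack of ring B at C4a may compete with loss of methanol from the adduct. Fallback: close O1–C8a by palladium-catalysed aryl etherification. Bought 2-bromo-4-hydroxybenzaldehyde is O-allylated to 2-bromo-4-(prop-2-en-1-yloxy)benzaldehyde F1, reduced with NaBH4 to [2-bromo-4-(prop-2-en-1-yloxy)phenyl]methanol F2 and converted with PBr3 into 2-bromo-1-(bromomethyl)-4-(prop-2-en-1-yloxy)benzene F3. The fallback sets out from 13, whose sodium enolate is alkylated with F3 as in step 12 to give (4R)-4-benzyl-3-{(2R)-2-[3,4-bis(tert-butyldimethylsilyloxy)-2-methoxy-5-(2-methylbut-3-en-2-yl)phenyl]-3-[2-bromo-4-(prop-2-en-1-yloxy)phenyl]propanoyl}-1,3-oxazolidin-2-one F4. LiBH4 gives (2R)-2-[3,4-bis(tert-butyldimethylsilyloxy)-2-methoxy-5-(2-methylbut-3-en-2-yl)phenyl]-3-[2-bromo-4-(prop-2-en-1-yloxy)phenyl]propan-1-ol F5. Buchwald–Hartwig etherification (Pd(OAc)2, 2-(di-tert-butylphosphino)-1,1'-binaphthyl, Cs2CO3, toluene, 70 °C) closes ring C to (3R)-3-[3,4-bis(tert-butyldimethylsilyloxy)-2-methoxy-5-(2-methylbut-3-en-2-yl)phenyl]-7-(prop-2-en-1-yloxy)chroman F6. Deallylation as in step 15 comes back to the route at 24.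

**Step 16.** The triethylsilyl group may be lost before the oxidation is over, so that the C2 oxygen captures the phenoxonium ion; methanol may add at the ortho carbon; or C6' of ring B may attack C4a. Fallback: avoid the phenoxonium ion. Setting out from 20, the phenol is oxidised with singlet oxygen generated from KHSO5 (as 2KHSO5·KHSO4·K2SO4) and NaHCO3 in MeCN/H2O, with Na2S2O3 work-up, to the para-quinol 4-{(2R)-2-[3,4-bis(tert-butyldimethylsilyloxy)-2-methoxy-5-(2-methylbut-3-en-2-yl)phenyl]-3-(triethylsilyloxy)propyl}-4-hydroxycyclohexa-2,5-dien-1-one F7. PPTS in methanol frees 4-{(2R)-2-[3,4-bis(tert-butyldimethylsilyloxy)-2-methoxy-5-(2-methylbut-3-en-2-yl)phenyl]-3-hydroxypropyl}-4-hydroxycyclohexa-2,5-dien-1-one F8. DBU and then camphorsulfonic acid, as in step 17 but with loss of water, come back to the route at 24.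

**Step 5.** The free ortho-phenol formed at 185 °C may isomerise the tert-prenyl group (abnormal Claisen rearrangement), close onto the alkene or lose the prenyl group; silylation of the hindered O4' may stop halfway. Fallback: make the C5'–C bond by cross-coupling. Setting out from 4, bromination (NBS, MeCN, 0 °C) ortho to the 4-hydroxyl gives 5-bromo-3,4-dihydroxy-2-methoxybenzaldehyde F9. Silylation as in step 5 gives 5-bromo-3,4-bis(tert-butyldimethylsilyloxy)-2-methoxybenzaldehyde F10, and the Wittig reaction of step 6 gives 1-bromo-2,3-bis(tert-butyldimethylsilyloxy)-4-methoxy-5-(2-methoxyethenyl)benzene F11. A γ-selective Suzuki–Miyaura coupling with 3-methylbut-2-enylboronic acid pinacol ester (Pd(OAc)2, bulky biarylphosphine, K3PO4, THF/H2O, 40 °C) comes back to the route at 9. The coupling is placed after the Wittig step because an allylboronate would add to the aldehyde.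

**Step 12.** The hindered, aryl-substituted enolate may alkylate slowly; it may lose the auxiliary anion to a ketene; and the product, which has an acidic α-aryl hydrogen, may equilibrate and erode the diastereomer ratio. Fallback: direct enantioselective alkylation of the acid. Setting out from 11, the enediolate is formed with n-BuLi and the lithium amide of a C2-symmetric chiral tetramine (enantiomer chosen for the R centre) and alkylated with 16 to give (2R)-2-[3,4-bis(tert-butyldimethylsilyloxy)-2-methoxy-5-(2-methylbut-3-en-2-yl)phenyl]-3-[4-(prop-2-en-1-yloxy)phenyl]propanoic acid F12. Reduction with LiAlH4 (Et2O, 0 °C) comes back to the route at 18.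

**Step 7.** Hydrolysis of the aryl-conjugated enol ether may need acid strong enough to remove an aryl silyl group or to protonate the terminal alkene, and the arylacetaldehyde may condense with itself or oxidise in air. Fallback: reach the aldehyde by rearrangement instead of hydrolysis. Setting out from 8, Corey–Chaykovsky epoxidation (Me3SI, KN(SiMe3)2, THF, −10 °C to rt) gives 2-[3,4-bis(tert-butyldimethylsilyloxy)-2-methoxy-5-(2-methylbut-3-en-2-yl)phenyl]oxirane F13. Meinwald rearrangement with catalytic ZnBr2 in toluene (benzylic C–O cleavage and hydride shift) comes back to the route at 10.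

## Further compounds

F1 | step 17 | 2-bromo-4-(prop-2-en-1-yloxy)benzaldehyde | O=Cc1ccc(OCC=C)cc1Br
F2 | step 17 | [2-bromo-4-(prop-2-en-1-yloxy)phenyl]methanol | OCc1ccc(OCC=C)cc1Br
F3 | step 17 | 2-bromo-1-(bromomethyl)-4-(prop-2-en-1-yloxy)benzene | BrCc1ccc(OCC=C)cc1Br
F4 | step 17 | (4R)-4-benzyl-3-{(2R)-2-[3,4-bis(tert-butyldimethylsilyloxy)-2-methoxy-5-(2-methylbut-3-en-2-yl)phenyl]-3-[2-bromo-4-(prop-2-en-1-yloxy)phenyl]propanoyl}-1,3-oxazolidin-2-one | C=CC(C)(C)c1cc([C@@H](Cc2ccc(OCC=C)cc2Br)C(=O)N2C(=O)OC[C@H]2Cc2ccccc2)c(OC)c(O[Si](C)(C)C(C)(C)C)c1O[Si](C)(C)C(C)(C)C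
F5 | step 17 | (2R)-2-[3,4-bis(tert-butyldimethylsilyloxy)-2-methoxy-5-(2-methylbut-3-en-2-yl)phenyl]-3-[2-bromo-4-(prop-2-en-1-yloxy)phenyl]propan-1-ol | C=CC(C)(C)c1cc([C@@H](Cc2ccc(OCC=C)cc2Br)CO)c(OC)c(O[Si](C)(C)C(C)(C)C)c1O[Si](C)(C)C(C)(C)C
F6 | step 17 | (3R)-3-[3,4-bis(tert-butyldimethylsilyloxy)-2-methoxy-5-(2-methylbut-3-en-2-yl)phenyl]-7-(prop-2-en-1-yloxy)chroman | C=CC(C)(C)c1cc([C@@H]2COc3cc(OCC=C)ccc3C2)c(OC)c(O[Si](C)(C)C(C)(C)C)c1O[Si](C)(C)C(C)(C)C
F7 | step 16 | 4-{(2R)-2-[3,4-bis(tert-butyldimethylsilyloxy)-2-methoxy-5-(2-methylbut-3-en-2-yl)phenyl]-3-(triethylsilyloxy)propyl}-4-hydroxycyclohexa-2,5-dien-1-one | C=CC(C)(C)c1cc([C@@H](CC2(O)C=CC(=O)C=C2)CO[Si](CC)(CC)CC)c(OC)c(O[Si](C)(C)C(C)(C)C)c1O[Si](C)(C)C(C)(C)C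
F8 | step 16 | 4-{(2R)-2-[3,4-bis(tert-butyldimethylsilyloxy)-2-methoxy-5-(2-methylbut-3-en-2-yl)phenyl]-3-hydroxypropyl}-4-hydroxycyclohexa-2,5-dien-1-one | C=CC(C)(C)c1cc([C@@H](CC2(O)C=CC(=O)C=C2)CO)c(OC)c(O[Si](C)(C)C(C)(C)C)c1O[Si](C)(C)C(C)(C)C
F9 | step 5 | 5-bromo-3,4-dihydroxy-2-methoxybenzaldehyde | O=Cc1cc(Br)c(O)c(O)c1OC
F10 | step 5 | 5-bromo-3,4-bis(tert-butyldimethylsilyloxy)-2-methoxybenzaldehyde | O=Cc1cc(Br)c(O[Si](C)(C)C(C)(C)C)c(O[Si](C)(C)C(C)(C)C)c1OC
F11 | step 5 | 1-bromo-2,3-bis(tert-butyldimethylsilyloxy)-4-methoxy-5-(2-methoxyethenyl)benzene (E/Z mixture) | COC=Cc1cc(Br)c(O[Si](C)(C)C(C)(C)C)c(O[Si](C)(C)C(C)(C)C)c1OC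
F12 | step 12 | (2R)-2-[3,4-bis(tert-butyldimethylsilyloxy)-2-methoxy-5-(2-methylbut-3-en-2-yl)phenyl]-3-[4-(prop-2-en-1-yloxy)phenyl]propanoic acid | C=CC(C)(C)c1cc([C@@H](Cc2ccc(OCC=C)cc2)C(=O)O)c(OC)c(O[Si](C)(C)C(C)(C)C)c1O[Si](C)(C)C(C)(C)C
F13 | step 7 | 2-[3,4-bis(tert-butyldimethylsilyloxy)-2-methoxy-5-(2-methylbut-3-en-2-yl)phenyl]oxirane (racemic) | C=CC(C)(C)c1cc(C2CO2)c(OC)c(O[Si](C)(C)C(C)(C)C)c1O[Si](C)(C)C(C)(C)C
A1 | alternative 1 | (3R)-3-[4-(benzyloxy)-2-methoxy-3-{[2-(trimethylsilyl)ethoxy]methoxy}phenyl]-7-(triisopropylsilyloxy)chroman | COc1c([C@@H]2COc3cc(O[Si](C(C)C)(C(C)C)C(C)C)ccc3C2)ccc(OCc2ccccc2)c1OCOCC[Si](C)(C)C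
A2 | alternative 1 | 1,3-dioxoisoindolin-2-yl (3R)-3-[4-(benzyloxy)-2-methoxy-3-{[2-(trimethylsilyl)ethoxy]methoxy}phenyl]-4-[2-bromo-5-(triisopropylsilyloxy)phenoxy]butanoate | COc1c([C@@H](CC(=O)ON2C(=O)c3ccccc3C2=O)COc2cc(O[Si](C(C)C)(C(C)C)C(C)C)ccc2Br)ccc(OCc2ccccc2)c1OCOCC[Si](C)(C)C
A3 | alternative 2 | 3-[4-(benzyloxy)-2-methoxy-3-(triisopropylsilyloxy)phenyl]-7-(triisopropylsilyloxy)-2H-chromene | COc1c(C2=Cc3ccc(O[Si](C(C)C)(C(C)C)C(C)C)cc3OC2)ccc(OCc2ccccc2)c1O[Si](C(C)C)(C(C)C)C(C)C
A4 | alternative 2 | 3-(triisopropylsilyloxy)phenol | Oc1cccc(O[Si](C(C)C)(C(C)C)C(C)C)c1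
A5 | alternative 2 | 2-[4-(benzyloxy)-2-methoxy-3-(triisopropylsilyloxy)phenyl]prop-2-enal | C=C(C=O)c1ccc(OCc2ccccc2)c(O[Si](C(C)C)(C(C)C)C(C)C)c1OC
A6 | alternative 3 | (R)-2-{2-[2,4-bis(tert-butyldimethylsilyloxy)phenyl]-1-[4-(tert-butyldimethylsilyloxy)-2-methoxy-5-(2-methylbut-3-en-2-yl)-3-{[2-(trimethylsilyl)ethoxy]methoxy}phenyl]ethyl}-4,4,5,5-tetramethyl-1,3,2-dioxaborolane | C=CC(C)(C)c1cc([C@@H](Cc2ccc(O[Si](C)(C)C(C)(C)C)cc2O[Si](C)(C)C(C)(C)C)B2OC(C)(C)C(C)(C)O2)c(OC)c(OCOCC[Si](C)(C)C)c1O[Si](C)(C)C(C)(C)C
A7 | alternative 3 | 1-bromo-4-(tert-butyldimethylsilyloxy)-2-methoxy-5-(2-methylbut-3-en-2-yl)-3-{[2-(trimethylsilyl)ethoxy]methoxy}benzene | Brc1cc(C(C)(C)C=C)c(O[Si](C)(C)C(C)(C)C)c(OCOCC[Si](C)(C)C)c1OC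
A8 | alternative 3 | 1-bromo-2,4-bis(tert-butyldimethylsilyloxy)benzene | Brc1ccc(O[Si](C)(C)C(C)(C)C)cc1O[Si](C)(C)C(C)(C)C
A9 | alternative 3 | 2-ethenyl-4,4,5,5-tetramethyl-1,3,2-dioxaborolane | C=CB1OC(C)(C)C(C)(C)O1
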